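**Retrosynthetic overview**
1. Target 29 ⇐ diene lactone 28 by a late, chemoselective peracid epoxidation of C1=C10 (oxirane formed last); the O3 acetate and O8 isovalerate are placed one after the other on the 3‑O‑TES/8‑O‑TBS lactone 24.
2. Lactone 24 ⇐ open‑chain allenyl (Z)‑enal 21 + CO2 in one nickel‑mediated operation: C11–C12 (CO2 carbon onto the central allene carbon) and C6–C7 (γ‑carbon of the resulting allyl nickel onto the formyl carbon); the aldehyde oxygen O6 then closes the lactone onto C12.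
3. Enabling feature: the terminal 1,2‑diene C7=C11=C13 next to the C8 silyloxy stereocentre; CO2 uptake at C11 turns C13–C11–C7 into a 2‑carboxylato‑allyl metal aimed at the C6 formyl group of the (Z)‑C4=C5 enal, so the new C6–C7 bond is shared by the ten‑membered carbocycle (C1–C10) and the lactone ring (O–C6–C7–C11–C12).
4. Enal 21 ⇐ (E)‑alkenyl iodide 5 (C8 from (S)‑glycidyl ether 1, C1=C10 by carboalumination) + (S)‑epoxy ketal 8 (C3), joined at C1–C2; the (Z)‑C4=C5 geometry is fixed in a temporary butenolide ring (13, O3–C6 bond, not in the target) that is opened by reduction; the allene is built from the C7 aldehyde.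
5. Order of ring formation: butenolide (temporary, opened again) → ten‑membered carbocycle and γ‑lactone together in the key step (through a transient nickelalactone) → oxirane.

Key step: step 16

Remark: positions are given in germacrane numbering (ring C1–C10, C11 the lactone α‑carbon, C12 its carbonyl carbon, C13 the exocyclic methylene carbon); (S)‑PMB glycidyl ether 1 is taken as a commercial building block.

**Route**

Step 1
Reactants: 1 (S)-2-{[(4-methoxybenzyl)oxy]methyl}oxirane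
Product: 2 (S)-1-[(4-methoxybenzyl)oxy]pent-4-yn-2-ol
Conditions: lithium acetylide–ethylenediamine complex (LiC≡CH·H2NCH2CH2NH2), DMSO, 0 °C to rt
Reagents that add atoms: lithium acetylide–ethylenediamine complex, [Li+].[C-]#C.NCCN
Why: SN2 opening of the terminal epoxide at its CH2 carbon by the acetylide (epoxide alkynylation) gives the homopropargylic alcohol, and the C8 stereocentre is taken unchanged from 1.

Step 2
Reactants: 2 (S)-1-[(4-methoxybenzyl)oxy]pent-4-yn-2-ol
Product: 3 (S)-tert-butyl({1-[(4-methoxybenzyl)oxy]pent-4-yn-2-yl}oxy)dimethylsilane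
Conditions: TBSCl, imidazole, DMF, rt
Reagents that add atoms: tert-butyldimethylsilyl chloride, CC(C)(C)[Si](C)(C)Cl
Why: Standard silylation of the secondary alcohol, which protects O8 through all organometallic steps.

Step 3
Reactants: 3 (S)-tert-butyl({1-[(4-methoxybenzyl)oxy]pent-4-yn-2-yl}oxy)dimethylsilane
Product: 5 tert-butyl({(2S,4E)-5-iodo-1-[(4-methoxybenzyl)oxy]-4-methylpent-4-en-2-yl}oxy)dimethylsilane, via alkenyldimethylalane 4 (not isolated)
Conditions: Me3Al, Cp2ZrCl2 (0.25 equiv), CH2Cl2, 0 °C to rt; then I2, THF, −30 °C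
Reagents that add atoms: trimethylaluminium, C[Al](C)C; iodine, II
Why: Negishi zirconium-catalysed carboalumination adds methyl and aluminium syn across the terminal alkyne (methyl on C10, aluminium on C1), and iodinolysis with retention gives the (E)-alkenyl iodide that carries the future C1=C10 geometry.

Step 4
Reactants: 6 2-methyl-2-vinyl-1,3-dioxolane
Product: 7 rac-2-methyl-2-(oxiran-2-yl)-1,3-dioxolane
Conditions: mCPBA, CH2Cl2, rt
Reagents that add atoms: 3-chloroperbenzoic acid, O=C(OO)c1cccc(Cl)c1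
Why: Prilezhaev epoxidation of the monosubstituted alkene, with the ketal stable to the buffered peracid.

Step 5
Reactants: 7 rac-2-methyl-2-(oxiran-2-yl)-1,3-dioxolane
Product: 8 (S)-2-methyl-2-(oxiran-2-yl)-1,3-dioxolane
Conditions: (R,R)-N,N′-bis(3,5-di-tert-butylsalicylidene)-1,2-cyclohexanediaminocobalt acetate (trivalent cobalt, 0.5 mol %), H2O (0.55 equiv), THF, 0 °C to rt; distillation
Reagents that add atoms: none
Why: Jacobsen hydrolytic kinetic resolution of a terminal epoxide, run with the catalyst antipode that hydrolyses (R)-7 faster so that (S)-8, the source of the C3 stereocentre, is recovered.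

Step 6
Reactants: 5 tert-butyl({(2S,4E)-5-iodo-1-[(4-methoxybenzyl)oxy]-4-methylpent-4-en-2-yl}oxy)dimethylsilane; 8 (S)-2-methyl-2-(oxiran-2-yl)-1,3-dioxolane
Product: 10 (1S,3E,6S)-6-[(tert-butyldimethylsilyl)oxy]-7-[(4-methoxybenzyl)oxy]-4-methyl-1-(2-methyl-1,3-dioxolan-2-yl)hept-3-en-1-ol, via alkenyllithium 9 (not isolated)
Conditions: t-BuLi (2.1 equiv), Et2O, −78 °C; then 8, BF3·OEt2, −78 °C
Reagents that add atoms: none
Why: Iodine–lithium exchange with retention of alkene geometry followed by BF3-assisted SN2 opening of the epoxide at its unhindered CH2 carbon forms the C1–C2 bond, and C3 keeps the configuration of 8 because its C–O bond is not touched.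

Step 7
Reactants: 10 (1S,3E,6S)-6-[(tert-butyldimethylsilyl)oxy]-7-[(4-methoxybenzyl)oxy]-4-methyl-1-(2-methyl-1,3-dioxolan-2-yl)hept-3-en-1-ol
Product: 11 (3S,5E,8S)-8-[(tert-butyldimethylsilyl)oxy]-3-hydroxy-9-[(4-methoxybenzyl)oxy]-6-methylnon-5-en-2-one
Conditions: PPTS, acetone–H2O (10:1), 50 °C
Reagents that add atoms: water, O
Why: Mild acid-catalysed hydrolysis of the dioxolane frees the methyl ketone at an acidity the secondary TBS and PMB ethers tolerate.

Step 8
Reactants: 11 (3S,5E,8S)-8-[(tert-butyldimethylsilyl)oxy]-3-hydroxy-9-[(4-methoxybenzyl)oxy]-6-methylnon-5-en-2-one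
Product: 13 (S)-5-{(2E,5S)-5-[(tert-butyldimethylsilyl)oxy]-6-[(4-methoxybenzyl)oxy]-3-methylhex-2-en-1-yl}-4-methylfuran-2(5H)-one, via phosphorane ester 12 (not isolated)
Conditions: Ph3P=C=C=O, toluene, 100 °C
Reagents that add atoms: (triphenylphosphoranylidene)ketene, O=C=C=P(c1ccccc1)(c1ccccc1)c1ccccc1
Why: Bestmann butenolide synthesis, in which O-acylation of the α-hydroxy ketone by the ketene ylide and intramolecular Wittig reaction of 12 with the methyl ketone close the 4-methylbutenolide, a ring that forces C3 and C6 cis on the C4=C5 bond.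

Step 9
Reactants: 13 (S)-5-{(2E,5S)-5-[(tert-butyldimethylsilyl)oxy]-6-[(4-methoxybenzyl)oxy]-3-methylhex-2-en-1-yl}-4-methylfuran-2(5H)-one
Product: 14 (2Z,4S,6E,9S)-9-[(tert-butyldimethylsilyl)oxy]-10-[(4-methoxybenzyl)oxy]-3,7-dimethyldeca-2,6-diene-1,4-diol
Conditions: DIBAL-H (i-Bu2AlH, 3.5 equiv), CH2Cl2, −78 to 0 °C; Rochelle salt (KNaC4H4O6)
Reagents that add atoms: none
Why: Exhaustive hydride reduction of the unsaturated lactone opens the temporary ring to the (Z)-ene-1,4-diol with the ring-enforced alkene geometry retained.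

Step 10
Reactants: 14 (2Z,4S,6E,9S)-9-[(tert-butyldimethylsilyl)oxy]-10-[(4-methoxybenzyl)oxy]-3,7-dimethyldeca-2,6-diene-1,4-diol
Product: 15 (2Z,4S,6E,9S)-9-[(tert-butyldimethylsilyl)oxy]-10-[(4-methoxybenzyl)oxy]-3,7-dimethyl-1,4-bis[(triethylsilyl)oxy]deca-2,6-diene
Conditions: Et3SiCl (2.5 equiv), imidazole, DMF, 0 °C to rt
Reagents that add atoms: chlorotriethylsilane, CC[Si](Cl)(CC)CC
Why: Double silylation gives a primary TES ether that can later be oxidised selectively and a secondary TES ether at O3 that can be removed in the presence of the O8 TBS ether.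

Step 11
Reactants: 15 (2Z,4S,6E,9S)-9-[(tert-butyldimethylsilyl)oxy]-10-[(4-methoxybenzyl)oxy]-3,7-dimethyl-1,4-bis[(triethylsilyl)oxy]deca-2,6-diene
Product: 16 (2S,4E,7S,8Z)-2-[(tert-butyldimethylsilyl)oxy]-4,8-dimethyl-7,10-bis[(triethylsilyl)oxy]deca-4,8-dien-1-ol
Conditions: DDQ, CH2Cl2–pH 7 buffer, 0 °C
Reagents that add atoms: none
Why: Oxidative cleavage of the PMB ether by DDQ frees the C7 primary alcohol and leaves the silyl ethers and both trisubstituted alkenes intact.

Step 12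
Reactants: 16 (2S,4E,7S,8Z)-2-[(tert-butyldimethylsilyl)oxy]-4,8-dimethyl-7,10-bis[(triethylsilyl)oxy]deca-4,8-dien-1-ol
Product: 17 (2S,4E,7S,8Z)-2-[(tert-butyldimethylsilyl)oxy]-4,8-dimethyl-7,10-bis[(triethylsilyl)oxy]deca-4,8-dienal
Conditions: Dess–Martin periodinane, NaHCO3, CH2Cl2, 0 °C to rt
Reagents that add atoms: none
Why: Buffered hypervalent-iodine oxidation of the only free alcohol gives the α-silyloxy aldehyde without epimerising C8.

Step 13
Reactants: 17 (2S,4E,7S,8Z)-2-[(tert-butyldimethylsilyl)oxy]-4,8-dimethyl-7,10-bis[(triethylsilyl)oxy]deca-4,8-dienal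
Product: 18 (3S,5E,8S,9Z)-3-[(tert-butyldimethylsilyl)oxy]-5,9-dimethyl-8,11-bis[(triethylsilyl)oxy]undeca-5,9-dien-1-yne
Conditions: dimethyl (1-diazo-2-oxopropyl)phosphonate, K2CO3, MeOH, 0 °C to rt
Reagents that add atoms: dimethyl (1-diazo-2-oxopropyl)phosphonate, COP(=O)(OC)C(=[N+]=[N-])C(C)=O
Why: Seyferth–Gilbert homologation in the Ohira–Bestmann variant converts the aldehyde into the terminal alkyne (C7≡C11) under carbonate conditions mild enough for the α-silyloxy stereocentre.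

Step 14
Reactants: 18 (3S,5E,8S,9Z)-3-[(tert-butyldimethylsilyl)oxy]-5,9-dimethyl-8,11-bis[(triethylsilyl)oxy]undeca-5,9-dien-1-yne
Product: 20 (4S,6E,9S,10Z)-4-[(tert-butyldimethylsilyl)oxy]-6,10-dimethyl-9,12-bis[(triethylsilyl)oxy]dodeca-1,2,6,10-tetraene, via propargylic amine 19 (not isolated)
Conditions: (CH2O)n, CuI (0.5 equiv), Cy2NH, dioxane, 100 °C
Reagents that add atoms: formaldehyde (as paraformaldehyde), C=O
Why: Crabbé allene homologation, in which the copper-mediated Mannich base 19 undergoes a 1,5-hydride shift with loss of imine to give the terminal 1,2-diene C7=C11=C13.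

Step 15
Reactants: 20 (4S,6E,9S,10Z)-4-[(tert-butyldimethylsilyl)oxy]-6,10-dimethyl-9,12-bis[(triethylsilyl)oxy]dodeca-1,2,6,10-tetraene
Product: 21 (2Z,4S,6E,9S)-9-[(tert-butyldimethylsilyl)oxy]-3,7-dimethyl-4-[(triethylsilyl)oxy]dodeca-2,6,10,11-tetraenal
Conditions: (COCl)2, DMSO, CH2Cl2, −78 to −40 °C; then Et3N, −78 to −30 °C
Reagents that add atoms: none
Why: Swern oxidation applied directly to the primary allylic TES ether (chloride-assisted desilylation by the chlorosulfonium salt, then the usual ylide collapse) gives the (Z)-enal while the secondary TES and TBS ethers stay, and the low temperature keeps the (Z) geometry.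

Step 16
Reactants: 21 (2Z,4S,6E,9S)-9-[(tert-butyldimethylsilyl)oxy]-3,7-dimethyl-4-[(triethylsilyl)oxy]dodeca-2,6,10,11-tetraenal
Product: 24 3β-[(triethylsilyl)oxy]-8α-[(tert-butyldimethylsilyl)oxy]-(1(10)E,4Z)-germacra-1(10),4,11(13)-trien-12,6α-olide (6β-H, 7α-H, trans-fused), via nickelalactone 22 (not isolated), via hydroxy acid 23 (not isolated)
Conditions: Ni(cod)2 (zerovalent nickel, 1.5 equiv), DBU (3 equiv), CO2 (1 atm), THF, 0 °C, 21 added by syringe pump (final 2 mM); then 1 M HCl, 0 °C to rt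
Reagents that add atoms: carbon dioxide, O=C=O
Why: Proposed new method: zerovalent nickel joins the terminal C11=C13 π bond of the 1,2-diene and CO2 by oxidative cyclisation to nickelalactone 22 (C11–C12 formed), a 2-carboxylato-allyl nickel whose γ-carbon C7 adds to the tethered C6 formyl group through a six-membered chair transition state (C6–C7 formed), and acidification gives hydroxy acid 23, in which O6 closes the lactone onto C12. The closest known reactions are the intermolecular nickel-mediated coupling of terminal allenes, CO2 and aldehydes and the chromium-mediated intramolecular 2-(alkoxycarbonyl)allylation of aldehydes that closes ten-membered germacranolide rings at this same bond, and the proposal merges the two. The five-membered nickelalactone closes by oxidative cyclisation and is only a relay, the ten-membered carbocycle closes by 10-exo-trig addition of the allyl metal to the C=O group, and the γ-lactone closes by 5-exo-trig acyl substitution. C7 is expected to be set by attack of the aldehyde on the allyl face anti to the C8 silyloxy group in the conformer that holds H8 in the allyl plane (1,3-allylic strain), which is also the face the C9 tether reaches, and C6 by the chair with the C5 substituent pseudo-equatorial on the syn (E) allyl isomer, which gives the anti adduct and hence the trans-fused lactone. The step needs carboxylation at the central allene carbon, γ- rather than α-attack of the allyl unit, survival of the (Z)-C4=C5 enal and ring closure rather than oligomerisation, and it relies for these on the unsubstituted allene terminus, the chelated nickelalactone, a β,β-disubstituted enal without acyloxy leaving group at 0 °C, and slow addition into excess nickel reagent.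

Step 17
Reactants: 24 3β-[(triethylsilyl)oxy]-8α-[(tert-butyldimethylsilyl)oxy]-(1(10)E,4Z)-germacra-1(10),4,11(13)-trien-12,6α-olide
Product: 25 3β-hydroxy-8α-[(tert-butyldimethylsilyl)oxy]-(1(10)E,4Z)-germacra-1(10),4,11(13)-trien-12,6α-olide
Conditions: PPTS, MeOH, 0 °C
Reagents that add atoms: none
Why: Selective acid-catalysed methanolysis of the secondary TES ether, which is far more labile than the hindered secondary TBS ether at O8.

Step 18
Reactants: 25 3β-hydroxy-8α-[(tert-butyldimethylsilyl)oxy]-(1(10)E,4Z)-germacra-1(10),4,11(13)-trien-12,6α-olide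
Product: 26 3β-acetoxy-8α-[(tert-butyldimethylsilyl)oxy]-(1(10)E,4Z)-germacra-1(10),4,11(13)-trien-12,6α-olide
Conditions: Ac2O, pyridine, DMAP (cat.), CH2Cl2, 0 °C
Reagents that add atoms: acetic anhydride, CC(=O)OC(C)=O
Why: DMAP-catalysed acetylation of the only free hydroxyl group installs the O3 acetate with retention at C3.

Step 19
Reactants: 26 3β-acetoxy-8α-[(tert-butyldimethylsilyl)oxy]-(1(10)E,4Z)-germacra-1(10),4,11(13)-trien-12,6α-olide
Product: 27 3β-acetoxy-8α-hydroxy-(1(10)E,4Z)-germacra-1(10),4,11(13)-trien-12,6α-olide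
Conditions: HF·pyridine, pyridine, THF, 0 °C to rt
Reagents that add atoms: none
Why: Buffered fluoride desilylation frees O8 under conditions that spare the acetate, the α-methylene lactone and the acid-sensitive 1(10),4-diene.

Step 20
Reactants: 27 3β-acetoxy-8α-hydroxy-(1(10)E,4Z)-germacra-1(10),4,11(13)-trien-12,6α-olide
Product: 28 3β-acetoxy-8α-(3-methylbutanoyloxy)-(1(10)E,4Z)-germacra-1(10),4,11(13)-trien-12,6α-olide
Conditions: 3-methylbutanoic anhydride, DMAP, Et3N, CH2Cl2, 0 °C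
Reagents that add atoms: 3-methylbutanoic anhydride, CC(C)CC(=O)OC(=O)CC(C)C
Why: Steglich-type acylation of the secondary alcohol, fast enough to outrun acyl migration of the lactone towards O8.

Step 21
Reactants: 28 3β-acetoxy-8α-(3-methylbutanoyloxy)-(1(10)E,4Z)-germacra-1(10),4,11(13)-trien-12,6α-olide
Product: 29 3β-acetoxy-1β,10α-epoxy-8α-(3-methylbutanoyloxy)-(4Z)-germacra-4,11(13)-dien-12,6α-olide, (1R,3S,6R,7R,8S,10R), the target
Conditions: mCPBA, NaHCO3, CH2Cl2, 0 °C
Reagents that add atoms: 3-chloroperbenzoic acid, O=C(OO)c1cccc(Cl)c1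
Why: Prilezhaev epoxidation is expected to pick C1=C10, the only alkene without an allylic C–O bond or carbonyl conjugation, to add syn so that the (E)-alkene gives the trans-oxirane, and to attack the outer face of the ring conformer with the C10 methyl on the β side, which gives the 1β,10α-epoxide.

**Compound list**
1 | (S)-2-{[(4-methoxybenzyl)oxy]methyl}oxirane | COc1ccc(COC[C@@H]2CO2)cc1 | starting material
2 | (S)-1-[(4-methoxybenzyl)oxy]pent-4-yn-2-ol | C#CC[C@H](O)COCc1ccc(OC)cc1 | intermediate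
3 | (S)-tert-butyl({1-[(4-methoxybenzyl)oxy]pent-4-yn-2-yl}oxy)dimethylsilane | C#CC[C@H](O[Si](C)(C)C(C)(C)C)COCc1ccc(OC)cc1 | intermediate
4 | dimethyl{(1E,4S)-4-[(tert-butyldimethylsilyl)oxy]-5-[(4-methoxybenzyl)oxy]-2-methylpent-1-en-1-yl}alane | C[Al](C)/C=C(\C)C[C@H](O[Si](C)(C)C(C)(C)C)COCc1ccc(OC)cc1 | intermediate
5 | tert-butyl({(2S,4E)-5-iodo-1-[(4-methoxybenzyl)oxy]-4-methylpent-4-en-2-yl}oxy)dimethylsilane | I/C=C(\C)C[C@H](O[Si](C)(C)C(C)(C)C)COCc1ccc(OC)cc1 | intermediate
6 | 2-methyl-2-vinyl-1,3-dioxolane | CC1(C=C)OCCO1 | starting material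
7 | rac-2-methyl-2-(oxiran-2-yl)-1,3-dioxolane | CC1(OCCO1)C2CO2 | intermediate
8 | (S)-2-methyl-2-(oxiran-2-yl)-1,3-dioxolane | CC1(OCCO1)[C@@H]2CO2 | intermediate
9 | {(1E,4S)-4-[(tert-butyldimethylsilyl)oxy]-5-[(4-methoxybenzyl)oxy]-2-methylpent-1-en-1-yl}lithium | [Li]/C=C(\C)C[C@H](O[Si](C)(C)C(C)(C)C)COCc1ccc(OC)cc1 | intermediate
10 | (1S,3E,6S)-6-[(tert-butyldimethylsilyl)oxy]-7-[(4-methoxybenzyl)oxy]-4-methyl-1-(2-methyl-1,3-dioxolan-2-yl)hept-3-en-1-ol | CC1(OCCO1)[C@@H](O)C/C=C(\C)C[C@H](O[Si](C)(C)C(C)(C)C)COCc2ccc(OC)cc2 | intermediate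
11 | (3S,5E,8S)-8-[(tert-butyldimethylsilyl)oxy]-3-hydroxy-9-[(4-methoxybenzyl)oxy]-6-methylnon-5-en-2-one | CC(=O)[C@@H](O)C/C=C(\C)C[C@H](O[Si](C)(C)C(C)(C)C)COCc1ccc(OC)cc1 | intermediate
12 | (3S,5E,8S)-8-[(tert-butyldimethylsilyl)oxy]-9-[(4-methoxybenzyl)oxy]-6-methyl-2-oxonon-5-en-3-yl (triphenylphosphoranylidene)acetate | CC(=O)[C@@H](OC(=O)C=P(c1ccccc1)(c1ccccc1)c1ccccc1)C/C=C(\C)C[C@H](O[Si](C)(C)C(C)(C)C)COCc1ccc(OC)cc1 | intermediate
13 | (S)-5-{(2E,5S)-5-[(tert-butyldimethylsilyl)oxy]-6-[(4-methoxybenzyl)oxy]-3-methylhex-2-en-1-yl}-4-methylfuran-2(5H)-one | CC1=CC(=O)O[C@H]1C/C=C(\C)C[C@H](O[Si](C)(C)C(C)(C)C)COCc2ccc(OC)cc2 | intermediate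
14 | (2Z,4S,6E,9S)-9-[(tert-butyldimethylsilyl)oxy]-10-[(4-methoxybenzyl)oxy]-3,7-dimethyldeca-2,6-diene-1,4-diol | OC/C=C(/C)[C@@H](O)C/C=C(\C)C[C@H](O[Si](C)(C)C(C)(C)C)COCc1ccc(OC)cc1 | intermediate
15 | (2Z,4S,6E,9S)-9-[(tert-butyldimethylsilyl)oxy]-10-[(4-methoxybenzyl)oxy]-3,7-dimethyl-1,4-bis[(triethylsilyl)oxy]deca-2,6-diene | CC[Si](CC)(CC)OC/C=C(/C)[C@@H](O[Si](CC)(CC)CC)C/C=C(\C)C[C@H](O[Si](C)(C)C(C)(C)C)COCc1ccc(OC)cc1 | intermediate
16 | (2S,4E,7S,8Z)-2-[(tert-butyldimethylsilyl)oxy]-4,8-dimethyl-7,10-bis[(triethylsilyl)oxy]deca-4,8-dien-1-ol | CC[Si](CC)(CC)OC/C=C(/C)[C@@H](O[Si](CC)(CC)CC)C/C=C(\C)C[C@H](O[Si](C)(C)C(C)(C)C)CO | intermediate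
17 | (2S,4E,7S,8Z)-2-[(tert-butyldimethylsilyl)oxy]-4,8-dimethyl-7,10-bis[(triethylsilyl)oxy]deca-4,8-dienal | CC[Si](CC)(CC)OC/C=C(/C)[C@@H](O[Si](CC)(CC)CC)C/C=C(\C)C[C@H](O[Si](C)(C)C(C)(C)C)C=O | intermediate
18 | (3S,5E,8S,9Z)-3-[(tert-butyldimethylsilyl)oxy]-5,9-dimethyl-8,11-bis[(triethylsilyl)oxy]undeca-5,9-dien-1-yne | CC[Si](CC)(CC)OC/C=C(/C)[C@@H](O[Si](CC)(CC)CC)C/C=C(\C)C[C@H](O[Si](C)(C)C(C)(C)C)C#C | intermediate
19 | (4S,6E,9S,10Z)-4-[(tert-butyldimethylsilyl)oxy]-N,N-dicyclohexyl-6,10-dimethyl-9,12-bis[(triethylsilyl)oxy]dodeca-6,10-dien-2-yn-1-amine | CC[Si](CC)(CC)OC/C=C(/C)[C@@H](O[Si](CC)(CC)CC)C/C=C(\C)C[C@H](O[Si](C)(C)C(C)(C)C)C#CCN(C1CCCCC1)C1CCCCC1 | intermediate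
20 | (4S,6E,9S,10Z)-4-[(tert-butyldimethylsilyl)oxy]-6,10-dimethyl-9,12-bis[(triethylsilyl)oxy]dodeca-1,2,6,10-tetraene | CC[Si](CC)(CC)OC/C=C(/C)[C@@H](O[Si](CC)(CC)CC)C/C=C(\C)C[C@H](O[Si](C)(C)C(C)(C)C)C=C=C | intermediate
21 | (2Z,4S,6E,9S)-9-[(tert-butyldimethylsilyl)oxy]-3,7-dimethyl-4-[(triethylsilyl)oxy]dodeca-2,6,10,11-tetraenal | O=C/C=C(/C)[C@@H](O[Si](CC)(CC)CC)C/C=C(\C)C[C@H](O[Si](C)(C)C(C)(C)C)C=C=C | intermediate
22 | nickelalactone from the allene terminus of 21 and CO2: 1-oxa-2-nickelacyclopentan-5-one with nickel on C13 and on the carboxylate oxygen and an (E)-C7=C11 alkylidene at C11 (DBU ligands not drawn) | O=C/C=C(/C)[C@@H](O[Si](CC)(CC)CC)C/C=C(\C)C[C@H](O[Si](C)(C)C(C)(C)C)/C=C1/C[Ni]OC1=O | intermediate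
23 | 3β-[(triethylsilyl)oxy]-8α-[(tert-butyldimethylsilyl)oxy]-6α-hydroxy-(1(10)E,4Z)-germacra-1(10),4,11(13)-trien-12-oic acid (6β-H, 7α-H) | OC(=O)C(=C)[C@H]1[C@H](O)/C=C(/C)[C@@H](O[Si](CC)(CC)CC)C/C=C(\C)C[C@@H]1O[Si](C)(C)C(C)(C)C | intermediate
24 | 3β-[(triethylsilyl)oxy]-8α-[(tert-butyldimethylsilyl)oxy]-(1(10)E,4Z)-germacra-1(10),4,11(13)-trien-12,6α-olide (6β-H, 7α-H) | C=C1C(=O)O[C@@H]2/C=C(/C)[C@@H](O[Si](CC)(CC)CC)C/C=C(\C)C[C@H](O[Si](C)(C)C(C)(C)C)[C@@H]12 | intermediate
25 | 3β-hydroxy-8α-[(tert-butyldimethylsilyl)oxy]-(1(10)E,4Z)-germacra-1(10),4,11(13)-trien-12,6α-olide | C=C1C(=O)O[C@@H]2/C=C(/C)[C@@H](O)C/C=C(\C)C[C@H](O[Si](C)(C)C(C)(C)C)[C@@H]12 | intermediate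
26 | 3β-acetoxy-8α-[(tert-butyldimethylsilyl)oxy]-(1(10)E,4Z)-germacra-1(10),4,11(13)-trien-12,6α-olide | C=C1C(=O)O[C@@H]2/C=C(/C)[C@@H](OC(C)=O)C/C=C(\C)C[C@H](O[Si](C)(C)C(C)(C)C)[C@@H]12 | intermediate
27 | 3β-acetoxy-8α-hydroxy-(1(10)E,4Z)-germacra-1(10),4,11(13)-trien-12,6α-olide | C=C1C(=O)O[C@@H]2/C=C(/C)[C@@H](OC(C)=O)C/C=C(\C)C[C@H](O)[C@@H]12 | intermediate
28 | 3β-acetoxy-8α-(3-methylbutanoyloxy)-(1(10)E,4Z)-germacra-1(10),4,11(13)-trien-12,6α-olide | C=C1C(=O)O[C@@H]2/C=C(/C)[C@@H](OC(C)=O)C/C=C(\C)C[C@H](OC(=O)CC(C)C)[C@@H]12 | intermediate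
29 | 3β-acetoxy-1β,10α-epoxy-8α-(3-methylbutanoyloxy)-(4Z)-germacra-4,11(13)-dien-12,6α-olide, (1R,3S,6R,7R,8S,10R) | C=C1C(=O)O[C@@H]2/C=C(/C)[C@@H](OC(C)=O)C[C@H]3O[C@]3(C)C[C@H](OC(=O)CC(C)C)[C@@H]12 | target

**Step count and risks**
Total step count: 21. Longest linear sequence: 19 steps (steps 1–3 and 6–21); steps 4–5 make epoxide 8 on a side branch.

Steps most likely to fail:

1. Step 16 (proposed new method). The ten-membered ring closure may be slower than protonation, dimerisation or a second carboxylation of the carboxylato-allyl nickel. The amidine base may isomerise the (Z)-enal. Closure through the other allyl geometry would give the cis-fused lactone. The fallback uses only known chemistry, sets out from aldehyde 17 and comes back at lactone 24. A Morita–Baylis–Hillman reaction of 17 with methyl acrylate (DABCO) gives methyl (4S,6E,9S,10Z)-4-[(tert-butyldimethylsilyl)oxy]-3-hydroxy-6,10-dimethyl-2-methylidene-9,12-bis[(triethylsilyl)oxy]dodeca-6,10-dienoate F1, and acetylation (Ac2O, DMAP) gives its acetate F2. Swern oxidation of the primary TES ether as in step 15 gives the enal F3, and SN2′ displacement of the allylic acetate with LiBr gives the (Z)-2-(bromomethyl)enoate F4. CrCl2 (divalent chromium) in THF–DMF under high dilution then closes the ten-membered ring by the precedented intramolecular Nozaki–Hiyama allylation of the formyl group, and lactonisation of the resulting alkoxide onto the methyl ester on work-up gives 24. In this variant C11–C12 is bought with the acrylate, and the ring closure forms only C6–C7 and the lactone C–O bond.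

2. Step 21. Substrate control may give poor facial selectivity, and the peracid or its acid may cause over-oxidation at C4=C5 or transannular cyclisation of the diene. The fallback goes from 28 directly to 29 by Shi epoxidation (D-fructose-derived ketone catalyst, Oxone (2KHSO5·KHSO4·K2SO4), K2CO3-buffered MeCN–dimethoxymethane–H2O, 0 °C). Here the chiral dioxirane, which delivers (R,R)-epoxides from (E)-trisubstituted alkenes of this pattern, selects the alkene face instead of the ring conformation, under non-acidic conditions; no new compound is made.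

3. Step 6. The fragment union may suffer from proton transfer or decomposition of the alkenyllithium, Lewis-acid attack on the ketal, or sluggish epoxide opening. The fallback sets out from alkyne 3 and comes back at butenolide 13, and builds C3 by carbonyl addition instead. Alkenylalane 4, formed as in step 3, is treated with n-BuLi and ethylene oxide to give (3E,6S)-6-[(tert-butyldimethylsilyl)oxy]-7-[(4-methoxybenzyl)oxy]-4-methylhept-3-en-1-ol F5. Dess–Martin oxidation gives the β,γ-unsaturated aldehyde F6, which is used at once. Enantioselective addition of the zinc alkynylide of methyl propiolate (Me2Zn, ProPhenol ligand of the antipode that gives the (S)-carbinol) gives the γ-hydroxy ynoate F7. Syn-carbocupration with Me2CuLi at −78 °C, with lactonisation on work-up, gives 13.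

**Further compounds**
F1 | step 16 | methyl (4S,6E,9S,10Z)-4-[(tert-butyldimethylsilyl)oxy]-3-hydroxy-6,10-dimethyl-2-methylidene-9,12-bis[(triethylsilyl)oxy]dodeca-6,10-dienoate (both C3 epimers) | CC[Si](CC)(CC)OC/C=C(/C)[C@@H](O[Si](CC)(CC)CC)C/C=C(\C)C[C@H](O[Si](C)(C)C(C)(C)C)C(O)C(=C)C(=O)OC
F2 | step 16 | methyl (4S,6E,9S,10Z)-3-acetoxy-4-[(tert-butyldimethylsilyl)oxy]-6,10-dimethyl-2-methylidene-9,12-bis[(triethylsilyl)oxy]dodeca-6,10-dienoate | CC[Si](CC)(CC)OC/C=C(/C)[C@@H](O[Si](CC)(CC)CC)C/C=C(\C)C[C@H](O[Si](C)(C)C(C)(C)C)C(OC(C)=O)C(=C)C(=O)OC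
F3 | step 16 | methyl (4S,6E,9S,10Z)-3-acetoxy-4-[(tert-butyldimethylsilyl)oxy]-6,10-dimethyl-2-methylidene-12-oxo-9-[(triethylsilyl)oxy]dodeca-6,10-dienoate | O=C/C=C(/C)[C@@H](O[Si](CC)(CC)CC)C/C=C(\C)C[C@H](O[Si](C)(C)C(C)(C)C)C(OC(C)=O)C(=C)C(=O)OC
F4 | step 16 | methyl (2Z,4S,6E,9S,10Z)-2-(bromomethyl)-4-[(tert-butyldimethylsilyl)oxy]-6,10-dimethyl-12-oxo-9-[(triethylsilyl)oxy]dodeca-2,6,10-trienoate | O=C/C=C(/C)[C@@H](O[Si](CC)(CC)CC)C/C=C(\C)C[C@H](O[Si](C)(C)C(C)(C)C)/C=C(\CBr)C(=O)OC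
F0 | step 21 | none | none
F5 | step 6 | (3E,6S)-6-[(tert-butyldimethylsilyl)oxy]-7-[(4-methoxybenzyl)oxy]-4-methylhept-3-en-1-ol | OCC/C=C(\C)C[C@H](O[Si](C)(C)C(C)(C)C)COCc1ccc(OC)cc1
F6 | step 6 | (3E,6S)-6-[(tert-butyldimethylsilyl)oxy]-7-[(4-methoxybenzyl)oxy]-4-methylhept-3-enal | O=CC/C=C(\C)C[C@H](O[Si](C)(C)C(C)(C)C)COCc1ccc(OC)cc1
F7 | step 6 | methyl (4S,6E,9S)-9-[(tert-butyldimethylsilyl)oxy]-4-hydroxy-10-[(4-methoxybenzyl)oxy]-7-methyldec-6-en-2-ynoate | COC(=O)C#C[C@@H](O)C/C=C(\C)C[C@H](O[Si](C)(C)C(C)(C)C)COCc1ccc(OC)cc1
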